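**Plan**

- The retrosynthesis first cuts the depside ester bond between the carboxyl carbon of ring B and the C4 oxygen of ring A; both halves are then the same 2,4-dioxygenated 6-(2-oxoheptyl)benzoic acid.
- In that acid, taken as its lactone (isocoumarin), the ring C6–CH2 bond and the lactone C–O bond are cut, leading back to 2,4-bis(benzyloxy)benzoic acid and a hexanoyl sulfoxonium ylide.
- The enabling feature: in each ring C6 is the only carbon ortho to the carboxyl-bearing C1 that carries no oxygen, and its substituent is an acylmethyl group (CH2–CO–C5H11), the equivalent of an acyl carbene.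
- Forward: the annulation closes the isocoumarin ring (the only ring made), KOH reopens it, and the keto acid is carried on as benzyl ester and dioxolane; this one intermediate is divided into the acid partner (ring B) and the phenol partner (ring A).
- The partners are joined by esterification at the C4 hydroxyl of ring A, the ketones are unmasked and all benzyl groups are removed by hydrogenolysis. The target has no stereocentre, so no stereochemistry has to be set.

Key step: step 4

Remark: benzyl bromide and 1,2-bis(trimethylsilyloxy)ethane are used as unnumbered reagents. The open keto acid that passes through the key step unisolated is the isolated product of the step that follows it.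

**Route**

Step 1
Reactants: 1 2,4-dihydroxybenzoic acid
Product: 2 benzyl 2,4-bis(benzyloxy)benzoate
Conditions: BnBr, K2CO3, DMF, 80 °C
Reagents that add atoms: benzyl bromide, BrCc1ccccc1
Why: Williamson etherification of both phenols and O-alkylation of the carboxylate (SN2 on benzyl bromide) should go to completion in warm DMF, the heat being needed for the hydrogen-bonded C2 hydroxyl.

Step 2
Reactants: 2 benzyl 2,4-bis(benzyloxy)benzoate
Product: 3 2,4-bis(benzyloxy)benzoic acid
Conditions: KOH, MeOH/THF/H2O, reflux; then 1 M HCl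
Reagents that add atoms: potassium hydroxide, [K+].[OH-]
Why: Saponification (acyl substitution by hydroxide) of a benzoate with only one ortho substituent should be fast and leaves the aryl benzyl ethers untouched.

Step 3
Reactants: 4 trimethylsulfoxonium iodide; 5 hexanoyl chloride
Product: 7 1-[dimethyl(oxo)-λ6-sulfanylidene]heptan-2-one, via dimethylsulfoxonium methylide 6 (not isolated)
Conditions: KOtBu, THF, reflux; then 5, 0 °C to rt
Reagents that add atoms: none
Why: Deprotonation of the sulfoxonium salt gives the Corey–Chaykovsky methylide, whose C-acylation by the acid chloride should give the stabilised keto sulfoxonium ylide, a second equivalent of methylide acting as the base.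

Step 4
Reactants: 3 2,4-bis(benzyloxy)benzoic acid; 7 1-[dimethyl(oxo)-λ6-sulfanylidene]heptan-2-one
Product: 9 6,8-bis(benzyloxy)-3-pentyl-1H-isochromen-1-one, via open keto acid 8 (not isolated)
Conditions: [Cp*RhCl2]2 (cat.), AgSbF6 (cat.), NaOAc (0.3 equiv), DCE, 100 °C
Reagents that add atoms: none
Why: Acetate-assisted concerted metalation–deprotonation at C6–H by the cationic Cp* complex of trivalent rhodium bound to the carboxylate gives a five-membered rhodacycle, ylide 7 binds through carbon and loses dimethyl sulfoxide to give a rhodium carbene, and migratory insertion followed by protonation releases keto acid 8 and the catalyst. The closest known reaction type is the C–H/O–H annulation of benzoic acids with acyl sulfoxonium ylides under Cp* complexes of trivalent rhodium, which gives 3-substituted isocoumarins. The lactone ring closes by 6-exo-trig addition of the carboxyl oxygen to the ketone carbonyl followed by loss of water, helped by the Lewis acidic metal salts at 100 °C. No stereocentre is formed. The step needs site selectivity for C6, which the benzyloxy group at C2 secures by occupying the only other position ortho to the carboxyl, and it needs a single insertion, which lactonisation secures by consuming the directing carboxylate.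

Step 5
Reactants: 9 6,8-bis(benzyloxy)-3-pentyl-1H-isochromen-1-one
Product: 8 2,4-bis(benzyloxy)-6-(2-oxoheptyl)benzoic acid
Conditions: KOH, EtOH/H2O, reflux; then cold 1 M HCl to pH 3
Reagents that add atoms: potassium hydroxide, [K+].[OH-]
Why: Alkaline hydrolysis of the enol lactone (acyl substitution, the enolate leaving group becoming the ketone) is made irreversible by carboxylate formation, and cold acidification should give the open keto acid, the same compound that passes through step 4 unisolated.

Step 6
Reactants: 8 2,4-bis(benzyloxy)-6-(2-oxoheptyl)benzoic acid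
Product: 10 benzyl 2,4-bis(benzyloxy)-6-(2-oxoheptyl)benzoate
Conditions: BnBr, KHCO3, DMF, rt
Reagents that add atoms: benzyl bromide, BrCc1ccccc1
Why: Carboxylate O-alkylation (SN2) is insensitive to the two ortho substituents, and bicarbonate is too weak a base to enolise the benzylic ketone or to let the acid lactonise.

Step 7
Reactants: 10 benzyl 2,4-bis(benzyloxy)-6-(2-oxoheptyl)benzoate
Product: 11 benzyl 2,4-bis(benzyloxy)-6-[(2-pentyl-1,3-dioxolan-2-yl)methyl]benzoate
Conditions: (TMSOCH2)2, TMSOTf (cat.), CH2Cl2, −78 °C to −20 °C; then pyridine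
Reagents that add atoms: 1,2-bis(trimethylsilyloxy)ethane, C[Si](C)(C)OCCO[Si](C)(C)C
Why: Noyori ketalisation transfers the glycol unit from its bis-silyl ether under aprotic conditions, driven by formation of hexamethyldisiloxane, at a temperature where the keto ester should not lactonise.

Step 8
Reactants: 11 benzyl 2,4-bis(benzyloxy)-6-[(2-pentyl-1,3-dioxolan-2-yl)methyl]benzoate
Product: 12 2,4-bis(benzyloxy)-6-[(2-pentyl-1,3-dioxolan-2-yl)methyl]benzoic acid
Conditions: KOH, DMSO/H2O, 90 °C; then cold 1 M HCl to pH 4, immediate extraction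
Reagents that add atoms: potassium hydroxide, [K+].[OH-]
Why: Saponification of a di-ortho-substituted benzoate needs the poorly solvated hydroxide of aqueous DMSO, benzyl ethers and the dioxolane are inert to base, and a brief cold acidification should spare the ketal.

Step 9
Reactants: 11 benzyl 2,4-bis(benzyloxy)-6-[(2-pentyl-1,3-dioxolan-2-yl)methyl]benzoate
Product: 14 benzyl 2,4-dihydroxy-6-[(2-pentyl-1,3-dioxolan-2-yl)methyl]benzoate, via dihydroxy acid ketal 13 (not isolated)
Conditions: H2 (1 atm), 10% Pd/C, EtOAc, rt; filter, evaporate; then BnBr (1 equiv), KHCO3, DMF, rt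
Reagents that add atoms: benzyl bromide, BrCc1ccccc1
Why: Hydrogenolysis removes all three O-benzyl groups, and carboxylate alkylation (SN2) under bicarbonate, which does not deprotonate the phenols, should restore only the benzyl ester, so the labile hydroxy acid is never stored.

Step 10
Reactants: 12 2,4-bis(benzyloxy)-6-[(2-pentyl-1,3-dioxolan-2-yl)methyl]benzoic acid; 14 benzyl 2,4-dihydroxy-6-[(2-pentyl-1,3-dioxolan-2-yl)methyl]benzoate
Product: 15 benzyl 4-({2,4-bis(benzyloxy)-6-[(2-pentyl-1,3-dioxolan-2-yl)methyl]benzoyl}oxy)-2-hydroxy-6-[(2-pentyl-1,3-dioxolan-2-yl)methyl]benzoate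
Conditions: DCC, DMAP (cat.), CH2Cl2, 0 °C to rt
Reagents that add atoms: none
Why: Steglich esterification under neutral conditions should acylate the C4 hydroxyl, the more acidic and unhindered phenol, because the C2 hydroxyl is held in a hydrogen bond to the neighbouring benzyl ester carbonyl.

Step 11
Reactants: 15 benzyl 4-({2,4-bis(benzyloxy)-6-[(2-pentyl-1,3-dioxolan-2-yl)methyl]benzoyl}oxy)-2-hydroxy-6-[(2-pentyl-1,3-dioxolan-2-yl)methyl]benzoate
Product: 16 benzyl 4-{[2,4-bis(benzyloxy)-6-(2-oxoheptyl)benzoyl]oxy}-2-hydroxy-6-(2-oxoheptyl)benzoate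
Conditions: 1 M HCl, THF, rt
Reagents that add atoms: water, O
Why: Acid-catalysed ketal hydrolysis through oxocarbenium ions should unmask both ketones in dilute acid at room temperature, conditions that aryl esters, benzyl esters and benzyl ethers tolerate.

Step 12
Reactants: 16 benzyl 4-{[2,4-bis(benzyloxy)-6-(2-oxoheptyl)benzoyl]oxy}-2-hydroxy-6-(2-oxoheptyl)benzoate
Product: 17 4-{[2,4-dihydroxy-6-(2-oxoheptyl)benzoyl]oxy}-2-hydroxy-6-(2-oxoheptyl)benzoic acid
Conditions: H2 (1 atm), 10% Pd/C, EtOAc, rt
Reagents that add atoms: none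
Why: Hydrogenolysis of the benzyl ester and the two aryl benzyl ethers under neutral conditions should leave the aliphatic ketones and the depside ester intact and give the target after filtration.

**Compound list**

1 | 2,4-dihydroxybenzoic acid | O=C(O)c1ccc(O)cc1O | starting material
2 | benzyl 2,4-bis(benzyloxy)benzoate | O=C(OCc1ccccc1)c1ccc(OCc2ccccc2)cc1OCc1ccccc1 | intermediate
3 | 2,4-bis(benzyloxy)benzoic acid | O=C(O)c1ccc(OCc2ccccc2)cc1OCc1ccccc1 | intermediate
4 | trimethylsulfoxonium iodide | C[S+](C)(C)=O.[I-] | starting material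
5 | hexanoyl chloride | CCCCCC(Cl)=O | starting material
6 | dimethylsulfoxonium methylide | C=S(C)(C)=O | intermediate
7 | 1-[dimethyl(oxo)-λ6-sulfanylidene]heptan-2-one | CCCCCC(=O)C=S(C)(C)=O | intermediate
8 | 2,4-bis(benzyloxy)-6-(2-oxoheptyl)benzoic acid | CCCCCC(=O)Cc1cc(OCc2ccccc2)cc(OCc2ccccc2)c1C(=O)O | intermediate
9 | 6,8-bis(benzyloxy)-3-pentyl-1H-isochromen-1-one | CCCCCC1=Cc2cc(OCc3ccccc3)cc(OCc3ccccc3)c2C(=O)O1 | intermediate
10 | benzyl 2,4-bis(benzyloxy)-6-(2-oxoheptyl)benzoate | CCCCCC(=O)Cc1cc(OCc2ccccc2)cc(OCc2ccccc2)c1C(=O)OCc1ccccc1 | intermediate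
11 | benzyl 2,4-bis(benzyloxy)-6-[(2-pentyl-1,3-dioxolan-2-yl)methyl]benzoate | CCCCCC1(Cc2cc(OCc3ccccc3)cc(OCc3ccccc3)c2C(=O)OCc2ccccc2)OCCO1 | intermediate
12 | 2,4-bis(benzyloxy)-6-[(2-pentyl-1,3-dioxolan-2-yl)methyl]benzoic acid | CCCCCC1(Cc2cc(OCc3ccccc3)cc(OCc3ccccc3)c2C(=O)O)OCCO1 | intermediate
13 | 2,4-dihydroxy-6-[(2-pentyl-1,3-dioxolan-2-yl)methyl]benzoic acid | CCCCCC1(Cc2cc(O)cc(O)c2C(=O)O)OCCO1 | intermediate
14 | benzyl 2,4-dihydroxy-6-[(2-pentyl-1,3-dioxolan-2-yl)methyl]benzoate | CCCCCC1(Cc2cc(O)cc(O)c2C(=O)OCc2ccccc2)OCCO1 | intermediate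
15 | benzyl 4-({2,4-bis(benzyloxy)-6-[(2-pentyl-1,3-dioxolan-2-yl)methyl]benzoyl}oxy)-2-hydroxy-6-[(2-pentyl-1,3-dioxolan-2-yl)methyl]benzoate | CCCCCC1(Cc2cc(OC(=O)c3c(OCc4ccccc4)cc(OCc4ccccc4)cc3CC3(CCCCC)OCCO3)cc(O)c2C(=O)OCc2ccccc2)OCCO1 | intermediate
16 | benzyl 4-{[2,4-bis(benzyloxy)-6-(2-oxoheptyl)benzoyl]oxy}-2-hydroxy-6-(2-oxoheptyl)benzoate | CCCCCC(=O)Cc1cc(OC(=O)c2c(OCc3ccccc3)cc(OCc3ccccc3)cc2CC(=O)CCCCC)cc(O)c1C(=O)OCc1ccccc1 | intermediate
17 | 4-{[2,4-dihydroxy-6-(2-oxoheptyl)benzoyl]oxy}-2-hydroxy-6-(2-oxoheptyl)benzoic acid | CCCCCC(=O)Cc1cc(OC(=O)c2c(O)cc(O)cc2CC(=O)CCCCC)cc(O)c1C(=O)O | target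

**Step count and risks**

Total: 12 steps. Longest linear sequence: 10 steps (steps 1, 2, 4, 5, 6, 7, 8 or 9, 10, 11, 12 from compound 1).

Steps most likely to fail:

1. Step 4. The free acid may protonate the ylide and be O-alkylated by it, the electron-rich acid may lose CO2 in the presence of the silver salt, or metalation may be slow beside a carboxylate twisted by the C2 benzyloxy group. Incomplete lactonisation would not matter, since step 5 converts 9 into 8 in any case. The fallback forms the benzylic C–C(=O) bond by enolate chemistry instead. It sets out from hexanoyl chloride 5, which with MeNHOMe·HCl and K2CO3 in CH2Cl2/H2O should give N-methoxy-N-methylhexanamide F1. Commercial methyl 2,4-dihydroxy-6-methylbenzoate F2 is benzylated with BnBr and K2CO3 in DMF to methyl 2,4-bis(benzyloxy)-6-methylbenzoate F3. Deprotonation of the ring methyl group of F3 with LiN(iPr)2 in THF at −78 °C and acylation of the benzylic anion with F1 should give, after aqueous work-up, methyl 2,4-bis(benzyloxy)-6-(2-oxoheptyl)benzoate F4. Saponification of F4 with KOH in aqueous DMSO at 90 °C and cold acidification then comes back to the route at keto acid 8.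

2. Step 10. The hindered O-acylisourea may rearrange to the N-acylurea before acyl transfer, a ketal oxygen may attack the activated acyl group, or some acylation may occur at the C2 hydroxyl. The fallback uses an isolable acyl donor and a preformed phenoxide. It sets out from acid 12, which with cyanuric fluoride and pyridine in CH2Cl2 at −10 °C should give 2,4-bis(benzyloxy)-6-[(2-pentyl-1,3-dioxolan-2-yl)methyl]benzoyl fluoride F7. F7 is added to phenol 14 and Cs2CO3 (1 equiv) in MeCN, where only the more acidic C4 hydroxyl is ionised, and the sequence comes back to the route at 15.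

3. Step 8. Hydroxide attack at the di-ortho-substituted ester may stall, and acidification may open the ketal and let the acid close back to the lactone. The fallback frees the acid by cleavage at the alkyl C–O bond instead. It sets out from keto acid 8, which with allyl bromide and KHCO3 in DMF should give allyl 2,4-bis(benzyloxy)-6-(2-oxoheptyl)benzoate F5. Ketalisation of F5 as in step 7 should give allyl 2,4-bis(benzyloxy)-6-[(2-pentyl-1,3-dioxolan-2-yl)methyl]benzoate F6. Pd(PPh3)4 (zerovalent palladium) with morpholine in THF at rt removes the allyl group of F6 without any acid and comes back to the route at 12; phenol partner 14 is still made from 11.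

**Further compounds**

F1 | step 4 | N-methoxy-N-methylhexanamide | CCCCCC(=O)N(C)OC
F2 | step 4 | methyl 2,4-dihydroxy-6-methylbenzoate | COC(=O)c1c(C)cc(O)cc1O
F3 | step 4 | methyl 2,4-bis(benzyloxy)-6-methylbenzoate | COC(=O)c1c(C)cc(OCc2ccccc2)cc1OCc1ccccc1
F4 | step 4 | methyl 2,4-bis(benzyloxy)-6-(2-oxoheptyl)benzoate | CCCCCC(=O)Cc1cc(OCc2ccccc2)cc(OCc2ccccc2)c1C(=O)OC
F5 | step 8 | allyl 2,4-bis(benzyloxy)-6-(2-oxoheptyl)benzoate | CCCCCC(=O)Cc1cc(OCc2ccccc2)cc(OCc2ccccc2)c1C(=O)OCC=C
F6 | step 8 | allyl 2,4-bis(benzyloxy)-6-[(2-pentyl-1,3-dioxolan-2-yl)methyl]benzoate | CCCCCC1(Cc2cc(OCc3ccccc3)cc(OCc3ccccc3)c2C(=O)OCC=C)OCCO1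
F7 | step 10 | 2,4-bis(benzyloxy)-6-[(2-pentyl-1,3-dioxolan-2-yl)methyl]benzoyl fluoride | CCCCCC1(Cc2cc(OCc3ccccc3)cc(OCc3ccccc3)c2C(F)=O)OCCO1
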